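## Analysis of the target

The target is a 2,3-dihydro-1-benzofuran in which ring A (the benzene ring) carries an acetyl group at C5 and a hydroxyl at C6 that is hydrogen-bonded to the acetyl carbonyl, and ring B is the dihydrofuran made of O1, C2, C3, C3a and C7a. C2 (S) carries an isopropenyl group and C3 (R) carries an ester oxygen; these are the only stereocentres and the two substituents are trans. The acyl part is a (Z)-2-(acetoxymethyl)but-2-enoate, with the carbonyl cis to the β-methyl group (angelate-type, the less stable alkene isomer). Its CH2OAc group is an allylic acetate on an acrylate, which nucleophiles and zerovalent palladium both attack easily. The C3 ester is benzylic, ortho to O1 and para to the C6 hydroxyl, so acid or base can expel the carboxylate and ring B then aromatises to the benzofuran, destroying both stereocentres. The hard part is therefore to set a trans C2/C3 pair in one absolute configuration on a labile ring and to have a hindered Z-acid on the benzylic oxygen without isomerising or eliminating it. The plan rests on one structural reading: C3 (bonded to C3a and the ester oxygen) and C2 (bonded to O1 and the isopropenyl carbon) are the two carbons of the enol-ester C=C of a 1-acyloxy-3-methylbuta-1,3-diene, so an iodophenol can deliver its aryl carbon to one end of that alkene and its ortho oxygen to the other.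

## Retrosynthetic reasoning

**Side-chain acetate (12 to 11 to 10).** The acetate C–O bond of the CH2OAc group is cut first, and the freed primary alcohol 11 is traced back to its silyl ether 10. An acrylate-bound allylic acetate would be ionised by zerovalent palladium and displaced by a phenoxide during the annulation, whereas a silyl ether is inert there. The forward steps must free the primary alcohol without forming a phenoxide para to the benzylic ester, and then acetylate that alcohol in preference to the chelated phenol.

**Ring B (10 to 9 plus 7).** The bonds C3a–C3 and O1–C2 are cut together. They are the only links between ring A and the two stereogenic carbons, so cutting them separates an achiral iodophenol 9 from an achiral dienyl ester 7 that already contains the complete acyl group. This gives convergence, and it means the sensitive benzylic alcohol never has to be acylated. The forward reaction has to send the aryl group to the oxygen-bearing diene carbon, choose one face of that alkene, and close the ring trans.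

**Enol ester (7 to 5 plus 6).** The O–C(vinyl) bond of the enol ester is cut, leading to acid 5 and enyne 6. Enol esters of aldehydes are not available by acylating an enolisable aldehyde with geometric control, but anti-Markovnikov addition of an acid to a terminal alkyne forms exactly this bond under neutral conditions. The geometry of the new alkene matters little, because it is erased in the allyl intermediate of the key step.

**Acid (5 to 4 to 3 to 2 to 1).** The bond between the alkenyl carbon and the carboxyl carbon is cut. The Z geometry corresponds to an anti addition of hydrogen and a carboxyl group across the triple bond of 1, with the carboxyl on the carbon that bears the hydroxymethyl group. A Morita–Baylis–Hillman-based route would give mainly the E isomer. Forward, a hydroxyl-directed trans-hydrostannation fixes both regiochemistry and geometry in 2, carbonylation with retention gives 3, and silylation and mild saponification give 5 by way of 4.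

**Iodide (9 to 8).** The C–I bond is cut. The carbon para to the chelated hydroxyl and ortho to the free one is the electronically preferred and less crowded site of 8, so direct iodination should suffice.

## Alternatives that were turned down

**Alternative 1:** The disconnection is O1–C7a, after the C2–C3 bond has been made by an organocatalytic aldol-type reaction that gives an anti diol. In the forward key step, the C2 alkoxide of 1-[5-[(1R,2S)-1,2-dihydroxy-3-methylbut-3-en-1-yl]-2,4-difluorophenyl]ethanone A2 displaces the fluorine para to the acetyl group and closes ring B. The product is 1-[(2S,3R)-6-fluoro-3-hydroxy-2-(prop-1-en-2-yl)-2,3-dihydro-1-benzofuran-5-yl]ethanone A1.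
- For it: intramolecular SNAr para to a ketone is dependable, the benzylic alkoxide of A2 cannot compete (it would close a four-membered ring), and the trans relationship of A1 is carried over unchanged from the diol A2. On precedent this route is stronger than the chosen one, since every reaction type is established.
- Against it: C6 of A1 still carries fluorine, which must be exchanged for oxygen by a second SNAr beside a base-sensitive benzylic carbinol. The methyl ketone is itself an enolisable partner in the step that forms A2 and would need masking. The isopropenyl group of A2 has to be made by methylenation next to an epimerisable centre. The hindered Z-acid must finally be attached to the benzylic alcohol, under conditions that invite Z-to-E isomerisation and elimination to the benzofuran.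
- Comparison: it is linear and several steps longer. The chosen route offers convergence instead, with the C6 hydroxyl present from the start and the ester already in place when C3 is created.

**Alternative 2:** The disconnection is C2–C3. In the forward key step, 5-acetyl-4-hydroxy-2-(propa-1,2-dien-1-yloxy)benzaldehyde A4 reacts with Ni(cod)2, a chiral ligand and ZnMe2. The aldehyde carbon is joined to the oxygen-bearing allene carbon and the central allene carbon is methylated, giving the cis diol 1-[(2S,3S)-3,6-dihydroxy-2-(prop-1-en-2-yl)-2,3-dihydro-1-benzofuran-5-yl]ethanone A3.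
- For it: ring B, the C2–C3 bond and the isopropenyl group arise in one operation from the very simple precursor A4. Up to A3 its step economy is as good as or better than that of the chosen route.
- Against it: the metallacycle delivers the cis isomer A3, so the ester has to be introduced with inversion at C3, on a benzylic carbinol para to a phenol that ionises and eliminates easily. ZnMe2 is consumed by the free phenol of A4 and can add to its aldehyde or ketone, so protection is needed. The allenyl aryl ether of A4 must be made by base isomerisation beside an aldehyde. The enantioselective form of this coupling is as unproven as the key step chosen here.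
- Comparison: it carries the same novelty risk and then adds a fragile inversion. The chosen route gives the trans ester directly.

**Alternative 3:** The disconnection is O1–C2 with a skeletal change, tracing the dihydrofuran back to a 2,2-dimethylchroman. In the forward key step, Tf2O activates the C3 hydroxyl of (3S,4R)-6-acetyl-7-(tert-butyldimethylsilyloxy)-3-hydroxy-2,2-dimethyl-3,4-dihydro-2H-chromen-4-yl (Z)-2-(acetoxymethyl)but-2-enoate A6. The ring oxygen, anti-periplanar to the equatorial leaving group, moves from the gem-dimethyl carbon to C3 with inversion, and the tertiary cation loses a proton. The product is (2S,3R)-5-acetyl-6-(tert-butyldimethylsilyloxy)-2-(prop-1-en-2-yl)-2,3-dihydro-1-benzofuran-3-yl (Z)-2-(acetoxymethyl)but-2-enoate A5.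
- For it: the stereocentres of A6 come from asymmetric epoxidation of a 2,2-dimethylchromene and a trans ring opening, both highly reliable. No palladium is involved, so the acid can carry its acetate from the beginning and A5 already holds the complete side chain. On both points it is stronger than the chosen strategy.
- Against it: in A6 a cation is generated next to a carbon bearing an ester whose carbonyl can participate, and next to an electron-rich benzylic position that can ionise. The linear chromene has to be built regioselectively. The phenol must be protected and freed, so A5 is still one step short of the target. The longest sequence is clearly longer.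
- Comparison: the chosen strategy is shorter and convergent but rests on an untested step. A silyl-protected variant of the ring contraction of A6 is therefore kept as the fallback for the key step.

Key step: step 7

## Route

Remark: the ligand antipode that leads to the (3R) series cannot be derived from precedent; step 7 is written for the BINAP enantiomer with which insertion favours the required face of the enol ester.

Remark: species that exist only on the metal within a catalytic cycle (arylpalladium, allylpalladium, ruthenium vinylidene) are treated as mechanism, not as numbered compounds.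

Step 1
Reactants: 1 but-2-yn-1-ol
Product: 2 (Z)-2-(tributylstannyl)but-2-en-1-ol
Conditions: Bu3SnH (1.1 equiv), [(C5Me5)RuCl]4 (1–2 mol%), CH2Cl2, rt
Reagents that add atoms: tributyltin hydride, CCCC[SnH](CCCC)CCCC
Why: Ruthenium-catalysed trans-hydrostannation of a propargylic alcohol; the free hydroxyl steers tin to the proximal alkyne carbon, and anti addition places tin cis to the methyl group, which fixes the later Z geometry of the acid.

Step 2
Reactants: 2 (Z)-2-(tributylstannyl)but-2-en-1-ol
Product: 3 methyl (Z)-2-(hydroxymethyl)but-2-enoate
Conditions: Pd(OAc)2 (5 mol%), Ph3As (20 mol%), 1,4-benzoquinone (1.5 equiv), CF3CO2H (cat.), CO (1 atm), MeOH, rt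
Reagents that add atoms: carbon monoxide, [C-]#[O+]; methanol, CO
Why: Oxidative alkoxycarbonylation of an alkenylstannane, known for 2-stannyl allylic alcohols, in which the free hydroxyl assists tin-to-palladium transfer; CO insertion and methanolysis proceed with retention, so the ester should end up cis to the methyl group, and benzoquinone returns zerovalent palladium to the divalent state.

Step 3
Reactants: 3 methyl (Z)-2-(hydroxymethyl)but-2-enoate
Product: 4 methyl (Z)-2-[(tert-butyldimethylsilyloxy)methyl]but-2-enoate
Conditions: TBSCl, imidazole, CH2Cl2, 0 °C to rt
Reagents that add atoms: tert-butyldimethylsilyl chloride, CC(C)(C)[Si](C)(C)Cl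
Why: Standard silylation of a primary alcohol; the silyl ether is the form of the allylic oxygen that zerovalent palladium does not ionise in step 7.

Step 4
Reactants: 4 methyl (Z)-2-[(tert-butyldimethylsilyloxy)methyl]but-2-enoate
Product: 5 (Z)-2-[(tert-butyldimethylsilyloxy)methyl]but-2-enoic acid
Conditions: LiOH·H2O, THF/H2O (3:1), 0 °C to rt; then 1 M HCl to pH 4 at 0 °C
Reagents that add atoms: lithium hydroxide, [Li+].[OH-]
Why: Saponification of a methyl ester; low temperature, the absence of alkoxide and a mildly acidic work-up should preserve the Z alkene and the primary silyl ether.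

Step 5
Reactants: 5 (Z)-2-[(tert-butyldimethylsilyloxy)methyl]but-2-enoic acid; 6 2-methylbut-1-en-3-yne
Product: 7 (1Z)-3-methylbuta-1,3-dien-1-yl (Z)-2-[(tert-butyldimethylsilyloxy)methyl]but-2-enoate
Conditions: Ru(η3-CH2C(CH3)CH2)2(Ph2P(CH2)4PPh2) (3 mol%), toluene, 60 °C, sealed tube; the volatile enyne in twofold excess
Reagents that add atoms: none
Why: Ruthenium-catalysed anti-Markovnikov addition of a carboxylic acid to a terminal alkyne (carboxylate attack on the α-carbon of a ruthenium vinylidene), known for this enyne to give (Z)-dienyl esters; it is a pure addition in which every atom of one molecule of 5 and one molecule of 6 ends up in 7, and the neutral conditions should leave the silyl ether and the Z-enoate untouched.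

Step 6
Reactants: 8 1-(2,4-dihydroxyphenyl)ethanone
Product: 9 1-(2,4-dihydroxy-5-iodophenyl)ethanone
Conditions: N-iodosuccinimide (1.0 equiv), CF3CO2H (10 mol%), MeCN, 0 °C to rt
Reagents that add atoms: N-iodosuccinimide, O=C1CCC(=O)N1I
Why: Electrophilic aromatic iodination; under acidic conditions the electrophile should enter at C5, para to the chelated hydroxyl and ortho to the free one, in preference to the crowded carbon between the two hydroxyls, and one equivalent limits di-iodination.

Step 7
Reactants: 9 1-(2,4-dihydroxy-5-iodophenyl)ethanone; 7 (1Z)-3-methylbuta-1,3-dien-1-yl (Z)-2-[(tert-butyldimethylsilyloxy)methyl]but-2-enoate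
Product: 10 (2S,3R)-5-acetyl-6-hydroxy-2-(prop-1-en-2-yl)-2,3-dihydro-1-benzofuran-3-yl (Z)-2-[(tert-butyldimethylsilyloxy)methyl]but-2-enoate
Conditions: Pd(OAc)2 (5 mol%), BINAP (6 mol%, whichever enantiomer leads to the 3R series), Ag2CO3 (1.5 equiv), 1,4-dioxane, 60 °C; the dienyl ester in 1.5-fold excess
Reagents that add atoms: none
Why: Proposed new method: zerovalent palladium (formed from Pd(OAc)2 and the bisphosphine) inserts into the C–I bond of 9, Ag2CO3 takes up iodide and the phenolic proton, and the resulting cationic divalent arylpalladium adds syn across the enol-ester C=C of 7 with the aryl group on the oxygen-bearing carbon (the electron-poor α-carbon of the polarised alkene, as in cationic Heck arylation of enol ethers), which forms C3a–C3 and leaves palladium as an η3-allyl over C2, the methyl-bearing carbon and the CH2 end. The phenoxide next to the new C–C bond then attacks the inner allyl carbon in a 5-exo closure that forms O1–C2 and ring B, regenerates zerovalent palladium and leaves the outer alkene as the isopropenyl group. The closest known reaction type is the palladium-catalysed heteroannulation of 2-iodophenols with 1,3-dienes, which has enantioselective versions for simple dienes but none for 1-acyloxy dienes, where the aryl group must go to the substituted terminus. C3 is set in the insertion under catalyst control: the chiral bisphosphine selects the face of the enol-ester alkene, the same event that is controlled in asymmetric Heck arylation of cyclic enol ethers. C2 is set in the closure under control of C3: the allyl can switch faces through its unsubstituted CH2 end, so the ring should close through the lower-energy arrangement with the isopropenyl group anti to the ester, and re-ionisation of the allylic aryl ether in the product would also lead toward the trans isomer. The step needs regioselectivity (aryl to C1 of the diene, not to the CH2 terminus), which the acyloxy polarisation and the halide-free cationic conditions are meant to provide. It also needs chemoselectivity, which the substrate provides: only the hydroxyl ortho to iodine can reach the allyl (the other is tied to the acetyl group), the trisubstituted enoate alkene is much less reactive toward carbopalladation than the diene, and the silyl ether is not ionised. Loss of the acyloxy group by β-elimination from the σ-bonded form of the intermediate is the main competing path and should be slowed once the η3-allyl has formed.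

Step 8
Reactants: 10 (2S,3R)-5-acetyl-6-hydroxy-2-(prop-1-en-2-yl)-2,3-dihydro-1-benzofuran-3-yl (Z)-2-[(tert-butyldimethylsilyloxy)methyl]but-2-enoate
Product: 11 (2S,3R)-5-acetyl-6-hydroxy-2-(prop-1-en-2-yl)-2,3-dihydro-1-benzofuran-3-yl (Z)-2-(hydroxymethyl)but-2-enoate
Conditions: HF·pyridine, pyridine, THF, 0 °C to rt
Reagents that add atoms: none
Why: Fluoride cleavage of a primary silyl ether; the pyridine-buffered reagent stays weakly acidic, so no phenoxide para to the benzylic ester is formed (which could expel the carboxylate), and the Z-enoate and both stereocentres should be untouched.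

Step 9
Reactants: 11 (2S,3R)-5-acetyl-6-hydroxy-2-(prop-1-en-2-yl)-2,3-dihydro-1-benzofuran-3-yl (Z)-2-(hydroxymethyl)but-2-enoate
Product: 12 (2S,3R)-5-acetyl-6-hydroxy-2-(prop-1-en-2-yl)-2,3-dihydro-1-benzofuran-3-yl (Z)-2-(acetoxymethyl)but-2-enoate
Conditions: AcCl (1.05 equiv), 2,4,6-collidine, CH2Cl2, −78 °C
Reagents that add atoms: acetyl chloride, CC(Cl)=O
Why: Chemoselective O-acetylation of a primary alcohol with an acid chloride and a hindered weak base at low temperature; the C6 phenol is deactivated by its hydrogen bond to the acetyl group and is not deprotonated by collidine, and no stereocentre is involved.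

## Compound list

1 | but-2-yn-1-ol | CC#CCO | starting material
2 | (Z)-2-(tributylstannyl)but-2-en-1-ol | C/C=C(/CO)[Sn](CCCC)(CCCC)CCCC | intermediate
3 | methyl (Z)-2-(hydroxymethyl)but-2-enoate | C/C=C(/CO)C(=O)OC | intermediate
4 | methyl (Z)-2-[(tert-butyldimethylsilyloxy)methyl]but-2-enoate | C/C=C(/CO[Si](C)(C)C(C)(C)C)C(=O)OC | intermediate
5 | (Z)-2-[(tert-butyldimethylsilyloxy)methyl]but-2-enoic acid | C/C=C(/CO[Si](C)(C)C(C)(C)C)C(=O)O | intermediate
6 | 2-methylbut-1-en-3-yne | C=C(C)C#C | starting material
7 | (1Z)-3-methylbuta-1,3-dien-1-yl (Z)-2-[(tert-butyldimethylsilyloxy)methyl]but-2-enoate | C=C(C)/C=C\OC(=O)/C(=C\C)CO[Si](C)(C)C(C)(C)C | intermediate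
8 | 1-(2,4-dihydroxyphenyl)ethanone | CC(=O)c1ccc(O)cc1O | starting material
9 | 1-(2,4-dihydroxy-5-iodophenyl)ethanone | CC(=O)c1cc(I)c(O)cc1O | intermediate
10 | (2S,3R)-5-acetyl-6-hydroxy-2-(prop-1-en-2-yl)-2,3-dihydro-1-benzofuran-3-yl (Z)-2-[(tert-butyldimethylsilyloxy)methyl]but-2-enoate | C=C(C)[C@@H]1Oc2cc(O)c(C(C)=O)cc2[C@H]1OC(=O)/C(=C\C)CO[Si](C)(C)C(C)(C)C | intermediate
11 | (2S,3R)-5-acetyl-6-hydroxy-2-(prop-1-en-2-yl)-2,3-dihydro-1-benzofuran-3-yl (Z)-2-(hydroxymethyl)but-2-enoate | C=C(C)[C@@H]1Oc2cc(O)c(C(C)=O)cc2[C@H]1OC(=O)/C(=C\C)CO | intermediate
12 | (2S,3R)-5-acetyl-6-hydroxy-2-(prop-1-en-2-yl)-2,3-dihydro-1-benzofuran-3-yl (Z)-2-(acetoxymethyl)but-2-enoate | C=C(C)[C@@H]1Oc2cc(O)c(C(C)=O)cc2[C@H]1OC(=O)/C(=C\C)COC(C)=O | target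

## Step count and least certain steps

Total: 9 steps. Longest linear sequence: 8 steps (steps 1, 2, 3, 4, 5, 7, 8, 9); step 6 is a one-step side branch.

**Step 7 (key step, new method).** Four things may go wrong:
- aryl transfer to the CH2 terminus of the diene instead of the oxygen-bearing carbon;
- β-acyloxy or β-hydride elimination before the oxygen closes the ring;
- poor facial selectivity in the insertion;
- acyl transfer from the enol ester to the phenol under the basic conditions.

The fallback uses known reaction types, sets out from 9 and 5, and rejoins the route at 11. Heck coupling of 9 with 2-methylbut-3-en-2-ol (Pd(OAc)2, P(o-tol)3, Et3N, MeCN, 80 °C) should give (E)-1-[2,4-dihydroxy-5-(3-hydroxy-3-methylbut-1-en-1-yl)phenyl]ethanone F1. Catalytic TsOH in warm toluene should close it to 1-(7-hydroxy-2,2-dimethyl-2H-chromen-6-yl)ethanone F2, whose linear ring fusion is fixed by the position of the iodine. Silylation (TBSOTf, 2,6-lutidine) gives 1-[7-(tert-butyldimethylsilyloxy)-2,2-dimethyl-2H-chromen-6-yl]ethanone F3. Jacobsen–Katsuki epoxidation follows, with NaOCl, 4-phenylpyridine N-oxide and the antipode of the (salen)MnCl complex (salen = N,N'-bis(3,5-di-tert-butylsalicylidene)-1,2-cyclohexanediamine) that delivers the (3S,4S) series. It gives 1-[(3S,4S)-7-(tert-butyldimethylsilyloxy)-3,4-epoxy-2,2-dimethyl-3,4-dihydro-2H-chromen-6-yl]ethanone F4. Acid 5 opens the epoxide at the benzylic carbon with inversion (excess 5, CH2Cl2, rt to 40 °C) to give (3S,4R)-6-acetyl-7-(tert-butyldimethylsilyloxy)-3-hydroxy-2,2-dimethyl-3,4-dihydro-2H-chromen-4-yl (Z)-2-[(tert-butyldimethylsilyloxy)methyl]but-2-enoate F5. Tf2O with 2,6-lutidine (CH2Cl2, −78 to 0 °C) then triggers the 1,2-shift of the ring oxygen with inversion at the carbinol carbon, a known type of ring contraction of 2,2-dimethylchroman-3-ol sulfonates, and proton loss gives (2S,3R)-5-acetyl-6-(tert-butyldimethylsilyloxy)-2-(prop-1-en-2-yl)-2,3-dihydro-1-benzofuran-3-yl (Z)-2-[(tert-butyldimethylsilyloxy)methyl]but-2-enoate F6. HF·pyridine removes both silyl groups and gives 11. The weak points of this fallback are partial loss of inversion in the epoxide opening at the electron-rich benzylic carbon and participation of the neighbouring ester in the cationic step.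

**Step 5.** What may go wrong: Markovnikov addition or loss of alkene geometry, oligomerisation of the volatile enyne, or Z-to-E isomerisation of the acid on the metal. The fallback sets out from 5 and rejoins at 10. 1-Chloro-N,N,2-trimethylprop-1-en-1-amine converts 5 under neutral conditions into (Z)-2-[(tert-butyldimethylsilyloxy)methyl]but-2-enoyl chloride F7. This O-acylates the potassium dienolate of 3-methylbut-2-enal (KOt-Bu, THF, −78 °C) and should give mainly (1E)-3-methylbuta-1,3-dien-1-yl (Z)-2-[(tert-butyldimethylsilyloxy)methyl]but-2-enoate F8. F8 takes the place of 7 in step 7: the allyl intermediate no longer carries the enol-ester geometry, so the same trans product 10 is expected, although the ligand antipode may have to be chosen again.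

**Step 6.** What may go wrong: iodination between the two hydroxyls, or twofold iodination, giving mixtures that are hard to separate. The fallback sets out from 8 and rejoins at 9. Bromination with N-bromosuccinimide (MeCN, 0 °C), the better established halogenation of this ketone, gives 1-(5-bromo-2,4-dihydroxyphenyl)ethanone F9, which is purified by crystallisation. A copper-catalysed aromatic Finkelstein reaction (CuI, NaI, trans-N,N'-dimethylcyclohexane-1,2-diamine, dioxane, 110 °C) then gives 9.

**Step 9.** What may go wrong: acetylation of the phenol as well, or base-induced expulsion of the C3 carboxylate through the para-phenoxide with aromatisation of ring B. The fallback leads from 11 to 12 by enzymatic transesterification (immobilised Candida antarctica lipase B, vinyl acetate, tert-butyl methyl ether, 30 °C). It is neutral and selects the primary alcohol; it makes no new compound, F0.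

## Further compounds

F1 | step 7 | (E)-1-[2,4-dihydroxy-5-(3-hydroxy-3-methylbut-1-en-1-yl)phenyl]ethanone | CC(=O)c1cc(/C=C/C(C)(C)O)c(O)cc1O
F2 | step 7 | 1-(7-hydroxy-2,2-dimethyl-2H-chromen-6-yl)ethanone | CC(=O)c1cc2c(cc1O)OC(C)(C)C=C2
F3 | step 7 | 1-[7-(tert-butyldimethylsilyloxy)-2,2-dimethyl-2H-chromen-6-yl]ethanone | CC(=O)c1cc2c(cc1O[Si](C)(C)C(C)(C)C)OC(C)(C)C=C2
F4 | step 7 | 1-[(3S,4S)-7-(tert-butyldimethylsilyloxy)-3,4-epoxy-2,2-dimethyl-3,4-dihydro-2H-chromen-6-yl]ethanone | CC(=O)c1cc2c(cc1O[Si](C)(C)C(C)(C)C)OC(C)(C)[C@H]3O[C@@H]23
F5 | step 7 | (3S,4R)-6-acetyl-7-(tert-butyldimethylsilyloxy)-3-hydroxy-2,2-dimethyl-3,4-dihydro-2H-chromen-4-yl (Z)-2-[(tert-butyldimethylsilyloxy)methyl]but-2-enoate | CC(=O)c1cc2c(cc1O[Si](C)(C)C(C)(C)C)OC(C)(C)[C@@H](O)[C@@H]2OC(=O)/C(=C\C)CO[Si](C)(C)C(C)(C)C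
F6 | step 7 | (2S,3R)-5-acetyl-6-(tert-butyldimethylsilyloxy)-2-(prop-1-en-2-yl)-2,3-dihydro-1-benzofuran-3-yl (Z)-2-[(tert-butyldimethylsilyloxy)methyl]but-2-enoate | C=C(C)[C@@H]1Oc2cc(O[Si](C)(C)C(C)(C)C)c(C(C)=O)cc2[C@H]1OC(=O)/C(=C\C)CO[Si](C)(C)C(C)(C)C
F7 | step 5 | (Z)-2-[(tert-butyldimethylsilyloxy)methyl]but-2-enoyl chloride | C/C=C(/CO[Si](C)(C)C(C)(C)C)C(Cl)=O
F8 | step 5 | (1E)-3-methylbuta-1,3-dien-1-yl (Z)-2-[(tert-butyldimethylsilyloxy)methyl]but-2-enoate | C=C(C)/C=C/OC(=O)/C(=C\C)CO[Si](C)(C)C(C)(C)C
F9 | step 6 | 1-(5-bromo-2,4-dihydroxyphenyl)ethanone | CC(=O)c1cc(Br)c(O)cc1O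
F0 | step 9 | none | none
A1 | alternative 1 | 1-[(2S,3R)-6-fluoro-3-hydroxy-2-(prop-1-en-2-yl)-2,3-dihydro-1-benzofuran-5-yl]ethanone | C=C(C)[C@@H]1Oc2cc(F)c(C(C)=O)cc2[C@H]1O
A2 | alternative 1 | 1-[5-[(1R,2S)-1,2-dihydroxy-3-methylbut-3-en-1-yl]-2,4-difluorophenyl]ethanone | C=C(C)[C@H](O)[C@H](O)c1cc(C(C)=O)c(F)cc1F
A3 | alternative 2 | 1-[(2S,3S)-3,6-dihydroxy-2-(prop-1-en-2-yl)-2,3-dihydro-1-benzofuran-5-yl]ethanone | C=C(C)[C@@H]1Oc2cc(O)c(C(C)=O)cc2[C@@H]1O
A4 | alternative 2 | 5-acetyl-4-hydroxy-2-(propa-1,2-dien-1-yloxy)benzaldehyde | CC(=O)c1cc(C=O)c(OC=C=C)cc1O
A5 | alternative 3 | (2S,3R)-5-acetyl-6-(tert-butyldimethylsilyloxy)-2-(prop-1-en-2-yl)-2,3-dihydro-1-benzofuran-3-yl (Z)-2-(acetoxymethyl)but-2-enoate | C=C(C)[C@@H]1Oc2cc(O[Si](C)(C)C(C)(C)C)c(C(C)=O)cc2[C@H]1OC(=O)/C(=C\C)COC(C)=O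
A6 | alternative 3 | (3S,4R)-6-acetyl-7-(tert-butyldimethylsilyloxy)-3-hydroxy-2,2-dimethyl-3,4-dihydro-2H-chromen-4-yl (Z)-2-(acetoxymethyl)but-2-enoate | CC(=O)c1cc2c(cc1O[Si](C)(C)C(C)(C)C)OC(C)(C)[C@@H](O)[C@@H]2OC(=O)/C(=C\C)COC(C)=O
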